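The key step exploits the substitution of ring A, read around the ring as C-a (carbonyl), C-b (methyl), C-c (methoxy), C-d (gem-dimethyl), C-e (carbonyl) and C-f (spiro carbon shared with ring B): three oxygenated carbons alternate with two methylated ones around a fully substituted carbon, the footprint of a ketene–ynol ether annulation that cannot aromatise. Ring A is therefore cut at three bonds into a ring B spiro cyclobutenone and 1-methoxypropyne, and one thermal pericyclic cascade rebuilds it together with the congested spiro junction. The cyclobutenone carries a silyl enol ether at the future C-a, which keeps the two enol ethers of the product distinct.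

Key step: step 15

Remarks
- Labels: in ring A, C-a is the carbonyl carbon next to the methyl-bearing alkene carbon C-b, C-c is the methoxy-bearing alkene carbon, C-d the gem-dimethyl carbon, C-e the carbonyl carbon next to C-d, and C-f the spiro carbon. Ring B runs from C-f through the isopropyl carbon and two methylenes to the quaternary pinane carbon (the former ketone carbon of nopinone), which is also bonded to C-f.
- Bonds of the key step: C-e to C-d, C-c to C-b, and C-e to C-f.
- Design of the precursor: the C-a oxygen carries triisopropylsilyl and the C-c oxygen methyl, so that fluoride frees C-a without competition from the methyl ether.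
- Stereochemical point: the configuration formed at C-f in step 15 is not what reaches the target. After step 16 ring A is pseudo-symmetric, and C-f becomes a stereocentre again only through the choice of arm in step 17.
- Assumption: (+)-β-pinene, tert-butyl 2-(diethoxyphosphoryl)acetate and 1-propynyllithium are purchased.

Step 1
Reactants: 1 (+)-β-pinene
Product: 3 (−)-nopinone, via ozonide 2 (not isolated)
Conditions: O3, CH2Cl2, −78 °C; then Me2S, −78 °C → rt
Reagents that add atoms: ozone [O-][O+]=O
Why: Ozonolysis with reductive work-up cleaves only the exocyclic C=C bond and leaves both bridgehead stereocentres of the pinane untouched.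

Step 2
Reactants: 3 (−)-nopinone; 4 tert-butyl 2-(diethoxyphosphoryl)acetate
Product: 5 tert-butyl nopinylideneacetate
Conditions: NaH, THF, 0 °C; then 3, 65 °C
Reagents that add atoms: none
Why: Horner–Wadsworth–Emmons olefination of the ketone gives the β,β-disubstituted enoate, whose alkene geometry is of no consequence, and the tert-butyl ester is chosen to resist 1,2-attack in step 7 and to be cleaved by acid in step 11.

Step 3
Reactants: 6 methyl 4-methyl-3-oxopentanoate
Product: 7 methyl (3S)-3-hydroxy-4-methylpentanoate
Conditions: H2 (50 bar), RuCl2[(R)-BINAP] (0.2 mol%), MeOH, 50 °C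
Reagents that add atoms: none
Why: Noyori asymmetric hydrogenation of the β-keto ester, in which the chelated RuCl2[(R)-BINAP] catalyst delivers hydrogen to the ketone face that gives the (S)-carbinol, the future isopropyl carbon of ring B.

Step 4
Reactants: 7 methyl (3S)-3-hydroxy-4-methylpentanoate
Product: 8 methyl (3S)-3-(tert-butyldimethylsilyloxy)-4-methylpentanoate
Conditions: t-BuMe2SiCl, imidazole, DMF, rt
Reagents that add atoms: tert-butyldimethylsilyl chloride CC(C)(C)[Si](C)(C)Cl
Why: Silyl ether formation masks the secondary alcohol for the organomagnesium step without touching the stereocentre.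

Step 5
Reactants: 8 methyl (3S)-3-(tert-butyldimethylsilyloxy)-4-methylpentanoate
Product: 9 (3S)-3-(tert-butyldimethylsilyloxy)-4-methylpentan-1-ol
Conditions: i-Bu2AlH (2.5 equiv), CH2Cl2, −78 → 0 °C; aq. potassium sodium tartrate
Reagents that add atoms: none
Why: Aluminium hydride reduction of the ester stops cleanly at the primary alcohol and does not affect the silyl ether or the stereocentre.

Step 6
Reactants: 9 (3S)-3-(tert-butyldimethylsilyloxy)-4-methylpentan-1-ol
Product: 10 (3S)-1-bromo-3-(tert-butyldimethylsilyloxy)-4-methylpentane
Conditions: CBr4, PPh3, 2,6-lutidine, CH2Cl2, 0 °C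
Reagents that add atoms: carbon tetrabromide BrC(Br)(Br)Br
Why: Appel bromination of the primary alcohol under buffered conditions keeps the silyl ether intact.

Step 7
Reactants: 5 tert-butyl nopinylideneacetate; 10 (3S)-1-bromo-3-(tert-butyldimethylsilyloxy)-4-methylpentane
Product: 13 tert-butyl ester bearing the quaternary pinane carbon, via Grignard reagent 11 (not isolated), via silyl ketene acetal 12 (not isolated)
Conditions: 10 (1.5 equiv), Mg, THF, 45 °C; then 5, CuBr·SMe2 (10 mol%), Me3SiCl, HMPA, THF, −78 → −20 °C; aq. NH4Cl
Reagents that add atoms: none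
Why: Copper-catalysed, chlorosilane-accelerated conjugate addition of a Grignard reagent to a β,β-disubstituted enoate, in which the alkyl group enters the β-carbon from the face opposite the gem-dimethyl bridge and so sets the quaternary pinane carbon of ring B with the acetate arm (future C-f) syn to that bridge.

Step 8
Reactants: 13 tert-butyl ester bearing the quaternary pinane carbon
Product: 14 secondary (3S)-alcohol
Conditions: Bu4NF, THF, rt
Reagents that add atoms: none
Why: Fluoride-mediated desilylation cleaves the silyl ether while the tert-butyl ester is inert, and the seven-membered lactone cannot compete.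

Step 9
Reactants: 14 secondary (3S)-alcohol
Product: 15 secondary (3S)-methanesulfonate
Conditions: MeSO2Cl, Et3N, CH2Cl2, 0 °C
Reagents that add atoms: methanesulfonyl chloride CS(=O)(=O)Cl
Why: O-Sulfonylation activates the carbinol with retention of its (S) configuration.

Step 10
Reactants: 15 secondary (3S)-methanesulfonate
Product: 16 ring B tert-butyl ester
Conditions: KN(SiMe3)2, THF, −78 → 25 °C
Reagents that add atoms: none
Why: Intramolecular ester enolate alkylation (5-exo-tet displacement with inversion) closes ring B and turns the (S)-mesylate carbon into the (R)-configured isopropyl carbon, while C-f forms as an epimer mixture that does not matter because it becomes sp2 in step 13.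

Step 11
Reactants: 16 ring B tert-butyl ester
Product: 17 ring B carboxylic acid
Conditions: CF3CO2H, CH2Cl2, 0 °C → rt
Reagents that add atoms: none
Why: Acidolysis of the tert-butyl ester with loss of isobutene frees the hindered acid without base and without risk to the saturated pinane.

Step 12
Reactants: 18 1-propynyllithium
Product: 20 triisopropyl(prop-1-yn-1-yloxy)silane, via lithium prop-1-yn-1-olate 19 (not isolated)
Conditions: t-BuOOH, LiN(SiMe3)2, THF, −78 °C; add 18, −78 → 0 °C; then i-Pr3SiOSO2CF3, −78 °C → rt
Reagents that add atoms: tert-butyl hydroperoxide CC(C)(C)OO; triisopropylsilyl trifluoromethanesulfonate CC(C)[Si](OS(=O)(=O)C(F)(F)F)(C(C)C)C(C)C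
Why: Oxygenation of the lithium acetylide by the lithium alkyl peroxide gives the ynolate, which the bulky silyl triflate traps on oxygen, a known route to silyl ynol ethers.

Step 13
Reactants: 17 ring B carboxylic acid; 20 triisopropyl(prop-1-yn-1-yloxy)silane
Product: 23 spiro 2-methyl-3-silyloxycyclobutenone, via acid chloride 21 (not isolated), via ketene 22 (not isolated)
Conditions: (COCl)2, DMF (cat.), CH2Cl2, 0 °C → rt, evaporate; Et3N, toluene, 60 °C; then 20 (1.1 equiv), 25 → 45 °C
Reagents that add atoms: none
Why: Dehydrochlorination gives a hindered dialkylketene that does not dimerise, and its [2+2] cycloaddition with the silyl ynol ether joins the ketene carbon to the methyl-bearing alkyne carbon and C-f to the oxygen-bearing carbon, the new spiro centre (alkyne expected anti to isopropyl) being erased in step 15.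

Step 14
Reactants: 24 chloroacetaldehyde dimethyl acetal
Product: 26 1-methoxypropyne, via sodium methoxyacetylide 25 (not isolated)
Conditions: NaNH2 (3 equiv), liquid NH3, −33 °C; then MeI, −40 °C; distil
Reagents that add atoms: iodomethane CI
Why: Twofold elimination from the chloroacetal with sodium amide gives the sodium alkoxyacetylide, which is C-methylated in liquid ammonia (acetylide alkylation).

Step 15
Reactants: 23 spiro 2-methyl-3-silyloxycyclobutenone; 26 1-methoxypropyne
Product: 30 spiro cyclohexa-2,4-dienone, via vinylketene 27 (not isolated), via alkenylcyclobutenone 28 (not isolated), via dienylketene 29 (not isolated)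
Conditions: 26 (3 equiv), toluene, 120 °C, sealed tube, dark
Reagents that add atoms: none
Why: Heating opens 23 by conrotatory 4π electrocyclic ring opening to vinylketene 27 (the spiro carbon becomes sp2), whose ketene carbon C-e bonds to the nucleophilic methyl-bearing carbon of 26 while C-b bonds to the oxygen-bearing carbon in a [2+2] cycloaddition; the resulting 28 reopens to dienylketene 29, and a disrotatory 6π electrocyclisation joins the slender sp-hybridised C-e to the fully substituted C-f. The closest known reaction type is the Danheiser benzannulation of cyclobutenones with alkoxyalkynes, which stops at a 6,6-disubstituted cyclohexa-2,4-dienone when the terminus carries no hydrogen. Ring A is closed by this thermally allowed six-electron electrocyclisation, a six-membered all-carbon closure that needs only the Z geometry at the double bond between C-b and C-c, which 28 and 29 reach by reversible ring opening. The new stereocentre C-f is controlled by the isopropyl group on the neighbouring ring B carbon, which should steer C-e to the opposite face of ring B, but either epimer is acceptable because C-f ceases to be a fixed stereocentre in step 16 and is set again in step 17. The one selectivity the step needs is the orientation of alkyne uptake, and the polarisation of the ynol ether (electron-rich carbon to the electrophilic ketene carbon) secures it. The silyl ether on C-a and the methyl ether on C-c emerge differentiated, which is what the endgame requires.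

Step 16
Reactants: 30 spiro cyclohexa-2,4-dienone
Product: 31 symmetric vinylogous ester
Conditions: Bu4NF, AcOH, THF, 0 °C
Reagents that add atoms: none
Why: Fluoride-mediated desilylation cleaves only the silyl enol ether and protonation gives the vinylogous acid, whose tautomers exchange the C-a and C-e arms so that C-f is no longer a fixed stereocentre.

Step 17
Reactants: 31 symmetric vinylogous ester
Product: 32 target CNP0307059.1
Conditions: KOt-Bu (1.05 equiv), MeI, t-BuOH–THF, 0 °C → rt
Reagents that add atoms: iodomethane CI
Why: C-Methylation of the delocalised triketone-type enolate (the classical gem-dimethylation of phloroglucinol-derived anions) should occur at C-d, the arm on the face of ring B where the isopropyl carbon carries only hydrogen, whereas C-b is flanked by isopropyl and by a pinane ring methylene, and this choice of arm sets the configuration at C-f.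

Compound list
1 | (+)-β-pinene, (1R,5R)-6,6-dimethyl-2-methylidenebicyclo[3.1.1]heptane | C=C1CC[C@@H]2C[C@H]1C2(C)C | starting material
2 | ozonide of 1 (spiro 1,2,4-trioxolane on the pinane ring, both spiro epimers) | C1OC2(OO1)CC[C@@H]1C[C@H]2C1(C)C | intermediate
3 | (−)-nopinone, (1S,5R)-6,6-dimethylbicyclo[3.1.1]heptan-2-one | O=C1CC[C@@H]2C[C@H]1C2(C)C | intermediate
4 | tert-butyl 2-(diethoxyphosphoryl)acetate | CCOP(=O)(CC(=O)OC(C)(C)C)OCC | starting material
5 | tert-butyl (E)-2-[(1S,5R)-6,6-dimethylbicyclo[3.1.1]heptan-2-ylidene]acetate (E drawn, geometry immaterial) | CC(C)(C)OC(=O)/C=C1\CC[C@@H]2C[C@H]1C2(C)C | intermediate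
6 | methyl 4-methyl-3-oxopentanoate | COC(=O)CC(=O)C(C)C | starting material
7 | methyl (3S)-3-hydroxy-4-methylpentanoate | COC(=O)C[C@H](O)C(C)C | intermediate
8 | methyl (3S)-3-(tert-butyldimethylsilyloxy)-4-methylpentanoate | COC(=O)C[C@H](O[Si](C)(C)C(C)(C)C)C(C)C | intermediate
9 | (3S)-3-(tert-butyldimethylsilyloxy)-4-methylpentan-1-ol | OCC[C@H](O[Si](C)(C)C(C)(C)C)C(C)C | intermediate
10 | (3S)-1-bromo-3-(tert-butyldimethylsilyloxy)-4-methylpentane | BrCC[C@H](O[Si](C)(C)C(C)(C)C)C(C)C | intermediate
11 | [(3S)-3-(tert-butyldimethylsilyloxy)-4-methylpentyl]magnesium bromide | Br[Mg]CC[C@H](O[Si](C)(C)C(C)(C)C)C(C)C | intermediate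
12 | tert-butyl trimethylsilyl ketene acetal of 13 (alkene geometry open) | CC(C)(C)OC(O[Si](C)(C)C)=C[C@@]1(CC[C@H](O[Si](C)(C)C(C)(C)C)C(C)C)CC[C@@H]2C[C@H]1C2(C)C | intermediate
13 | tert-butyl 2-[2-[(3S)-3-(tert-butyldimethylsilyloxy)-4-methylpentyl]-6,6-dimethylbicyclo[3.1.1]heptan-2-yl]acetate; bridgeheads as in 1, pentyl chain anti and acetate arm syn to the gem-dimethyl bridge | CC(C)(C)OC(=O)C[C@@]1(CC[C@H](O[Si](C)(C)C(C)(C)C)C(C)C)CC[C@@H]2C[C@H]1C2(C)C | intermediate
14 | (3S)-alcohol obtained from 13 by loss of the silyl group | CC(C)(C)OC(=O)C[C@@]1(CC[C@H](O)C(C)C)CC[C@@H]2C[C@H]1C2(C)C | intermediate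
15 | (3S)-methanesulfonate of 14 | CC(C)(C)OC(=O)C[C@@]1(CC[C@H](OS(C)(=O)=O)C(C)C)CC[C@@H]2C[C@H]1C2(C)C | intermediate
16 | ring B ester: tert-butyl 3-isopropylspiro[cyclopentane-1,2'-pinane]-2-carboxylate; (R) at the isopropyl carbon, ester carbon (both epimers) syn to the gem-dimethyl bridge | CC(C)(C)OC(=O)C1[C@@H](C(C)C)CC[C@@]12CC[C@@H]3C[C@H]2C3(C)C | intermediate
17 | ring B carboxylic acid (stereochemistry as in 16) | OC(=O)C1[C@@H](C(C)C)CC[C@@]12CC[C@@H]3C[C@H]2C3(C)C | intermediate
18 | 1-propynyllithium | [Li]C#CC | starting material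
19 | lithium prop-1-yn-1-olate | [Li]OC#CC | intermediate
20 | triisopropyl(prop-1-yn-1-yloxy)silane | CC#CO[Si](C(C)C)(C(C)C)C(C)C | intermediate
21 | acid chloride of 17 | ClC(=O)C1[C@@H](C(C)C)CC[C@@]12CC[C@@H]3C[C@H]2C3(C)C | intermediate
22 | ring B ketene (exocyclic C=C=O on the future C-f) | O=C=C1[C@@H](C(C)C)CC[C@@]12CC[C@@H]3C[C@H]2C3(C)C | intermediate
23 | spiro cyclobutenone: 2-methyl-3-(triisopropylsilyloxy)cyclobut-2-en-1-one spiro-fused through its sp3 ring carbon to ring B (carbonyl = future C-e; expected spiro epimer drawn, either serves) | CC(C)[Si](OC1=C(C)C(=O)[C@]12[C@@H](C(C)C)CC[C@@]21CC[C@@H]2C[C@H]1C2(C)C)(C(C)C)C(C)C | intermediate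
24 | chloroacetaldehyde dimethyl acetal (2-chloro-1,1-dimethoxyethane) | COC(CCl)OC | starting material
25 | sodium methoxyacetylide | [Na]C#COC | intermediate
26 | 1-methoxypropyne | CC#COC | intermediate
27 | vinylketene from ring opening of 23 (exocyclic alkene on ring B) | CC(=C=O)C(O[Si](C(C)C)(C(C)C)C(C)C)=C1[C@@H](C(C)C)CC[C@@]12CC[C@@H]3C[C@H]2C3(C)C | intermediate
28 | 3-methoxy-2,4-dimethyl-4-(1-silyloxyalkenyl)cyclobut-2-enone (epimers at the sp3 ring carbon C-b) | COC1=C(C)C(=O)C1(C)C(O[Si](C(C)C)(C(C)C)C(C)C)=C1[C@@H](C(C)C)CC[C@@]12CC[C@@H]3C[C@H]2C3(C)C | intermediate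
29 | dienylketene (ketene carbon C-e; Z double bond between C-b and C-c for closure) | CC(=C=O)C(OC)=C(C)C(O[Si](C(C)C)(C(C)C)C(C)C)=C1[C@@H](C(C)C)CC[C@@]12CC[C@@H]3C[C@H]2C3(C)C | intermediate
30 | spiro 3-methoxy-2,4-dimethyl-5-(triisopropylsilyloxy)cyclohexa-2,4-dienone (carbonyl C-e anti to isopropyl drawn) | COC1=C(C)C(=O)[C@]2(C(O[Si](C(C)C)(C(C)C)C(C)C)=C1C)[C@@H](C(C)C)CC[C@@]21CC[C@@H]2C[C@H]1C2(C)C | intermediate
31 | symmetric vinylogous ester: spiro 5-hydroxy-3-methoxy-2,4-dimethylcyclohexa-2,4-dienone in tautomeric equilibrium (C-f not fixed) | COC1=C(C)C(=O)C2(C(O)=C1C)[C@@H](C(C)C)CC[C@@]21CC[C@@H]2C[C@H]1C2(C)C | intermediate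
32 | CNP0307059.1 | COC1=C(C)C(=O)[C@@]2(C(=O)C1(C)C)[C@@H](C(C)C)CC[C@@]21CC[C@@H]2C[C@H]1C2(C)C | target

Total step count: 17
Longest linear sequence: 13 steps (from 6 through steps 3–11, 13 and 15–17)

Steps most likely to fail

Step 15. The vinylketene 27 or the dienylketene 29 may be drained off before the crowded 6π closure can occur, by a 1,5-hydrogen shift from the isopropyl-bearing ring B carbon to the ketene carbon, by uptake of a second alkyne or by oligomerisation. The stabilised silyloxycyclobutenone may also fail to open below its decomposition temperature. The fallback sets out from 15 and comes back at 30; it reverses the order of the two ring closures, so that ring A is made by an ordinary aromatising benzannulation and the spiro centre by alkylation. CF3CO2H converts 15 into acid mesylate F1. (COCl)2 and then Et3N give acid chloride F2 and tert-alkylketene F3, which adds 20 to give the 4-monosubstituted cyclobutenone F4 (its sp3 ring carbon bears hydrogen and the pinane carbon). Heating F4 with 26 in toluene at 80–100 °C should give the hexasubstituted phenol F5 (hydroxyl on C-e, methoxy on C-c, silyloxy on C-a, C-f bonded to the quaternary pinane carbon). KOt-Bu in t-BuOH then lets the phenoxide attack the mesylate through C-f (ipso alkylation with dearomatisation, 5-exo-tet, inversion at the isopropyl carbon). This closes ring B and delivers 30 or its C-f epimer, both of which enter step 16.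

Step 10. Elimination of the hindered secondary mesylate may outrun substitution, or the enolate carbon next to the quaternary centre may fail to reach the mesylate carbon. The fallback sets out from 3 and comes back at 17; it closes the ring with a slimmer, less basic nitrile anion and builds the quaternary centre on a more reactive acceptor, so it also replaces step 7. Knoevenagel condensation of 3 with ethyl cyanoacetate (NH4OAc, AcOH, toluene, water removal) gives alkylidene cyanoacetate F6. Grignard reagent 11 with CuI (10 mol%) adds anti to the gem-dimethyl bridge to give cyanoacetate adduct F7. Krapcho dealkoxycarbonylation (LiCl, wet DMSO, 150 °C) gives nitrile F8. Bu4NF gives hydroxy nitrile F9, and MeSO2Cl with Et3N gives mesylate nitrile F10. KN(SiMe3)2 closes ring B with inversion to spiro nitrile F11. i-Bu2AlH followed by aqueous acid gives aldehyde F12, and Pinnick oxidation (NaClO2, NaH2PO4, 2-methylbut-2-ene) gives 17.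

Step 17. The electrophile may not distinguish the two arms of the delocalised anion well enough (attack at C-b gives the C-f epimer of the target), and part of the anion may be methylated on oxygen. The fallback sets out from 17 and comes back at 32; the two alkynes change places, so that the carbon to be methylated is the only nucleophilic one and the arm is fixed by the configuration made in the annulation. Ketene 22, generated as in step 13, adds 26 to give methoxy cyclobutenone F13. Heating F13 with 20 gives dienone F14 (methyl ether on C-a, silyl ether on C-c), whose C-f epimers are now separable diastereomers; the one with C-e anti to isopropyl is taken on. Bu4NF and then MeI in THF methylate the 1,3-diketonate at C-d, the carbon between the C-c and C-e carbonyl groups, to give gem-dimethyl diketone F15. TsOH and HC(OMe)3 in MeOH then move the enol ether from the C-a oxygen to the less shielded C-c oxygen by acid-catalysed exchange and give 32; the unchanged isomer is returned to the equilibration.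

Further compounds
F1 | step 15 | acid mesylate: 2-[2-[(3S)-3-(methylsulfonyloxy)-4-methylpentyl]-6,6-dimethylbicyclo[3.1.1]heptan-2-yl]acetic acid (configuration as in 15) | OC(=O)C[C@@]1(CC[C@H](OS(C)(=O)=O)C(C)C)CC[C@@H]2C[C@H]1C2(C)C
F2 | step 15 | acid chloride of F1 | ClC(=O)C[C@@]1(CC[C@H](OS(C)(=O)=O)C(C)C)CC[C@@H]2C[C@H]1C2(C)C
F3 | step 15 | tert-alkylketene from F2 | O=C=C[C@@]1(CC[C@H](OS(C)(=O)=O)C(C)C)CC[C@@H]2C[C@H]1C2(C)C
F4 | step 15 | 2-methyl-4-(pinan-2-yl)-3-(triisopropylsilyloxy)cyclobut-2-enone (epimers at the sp3 ring carbon) | CC1=C(O[Si](C(C)C)(C(C)C)C(C)C)C(C1=O)[C@@]1(CC[C@H](OS(C)(=O)=O)C(C)C)CC[C@@H]2C[C@H]1C2(C)C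
F5 | step 15 | phenol: 3-methoxy-2,4-dimethyl-6-(pinan-2-yl)-5-(triisopropylsilyloxy)phenol carrying the mesylate chain | Oc1c(C)c(OC)c(C)c(O[Si](C(C)C)(C(C)C)C(C)C)c1[C@@]1(CC[C@H](OS(C)(=O)=O)C(C)C)CC[C@@H]2C[C@H]1C2(C)C
F6 | step 10 | ethyl 2-cyano-2-[(1S,5R)-6,6-dimethylbicyclo[3.1.1]heptan-2-ylidene]acetate (geometry open) | CCOC(=O)C(C#N)=C1CC[C@@H]2C[C@H]1C2(C)C
F7 | step 10 | cyanoacetate adduct bearing the quaternary pinane carbon (α-carbon epimers) | CCOC(=O)C(C#N)[C@@]1(CC[C@H](O[Si](C)(C)C(C)(C)C)C(C)C)CC[C@@H]2C[C@H]1C2(C)C
F8 | step 10 | nitrile: 2-[2-[(3S)-3-(tert-butyldimethylsilyloxy)-4-methylpentyl]-6,6-dimethylbicyclo[3.1.1]heptan-2-yl]acetonitrile | N#CC[C@@]1(CC[C@H](O[Si](C)(C)C(C)(C)C)C(C)C)CC[C@@H]2C[C@H]1C2(C)C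
F9 | step 10 | hydroxy nitrile | N#CC[C@@]1(CC[C@H](O)C(C)C)CC[C@@H]2C[C@H]1C2(C)C
F10 | step 10 | mesylate nitrile | N#CC[C@@]1(CC[C@H](OS(C)(=O)=O)C(C)C)CC[C@@H]2C[C@H]1C2(C)C
F11 | step 10 | spiro nitrile of ring B ((R) at the isopropyl carbon, epimers at the nitrile-bearing carbon) | N#CC1[C@@H](C(C)C)CC[C@@]12CC[C@@H]3C[C@H]2C3(C)C
F12 | step 10 | ring B aldehyde | O=CC1[C@@H](C(C)C)CC[C@@]12CC[C@@H]3C[C@H]2C3(C)C
F13 | step 17 | spiro 3-methoxy-2-methylcyclobut-2-enone on ring B | COC1=C(C)C(=O)[C@]12[C@@H](C(C)C)CC[C@@]21CC[C@@H]2C[C@H]1C2(C)C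
F14 | step 17 | spiro 5-methoxy-2,4-dimethyl-3-(triisopropylsilyloxy)cyclohexa-2,4-dienone (carbonyl anti to isopropyl) | CC(C)[Si](OC1=C(C)C(=O)[C@]2(C(OC)=C1C)[C@@H](C(C)C)CC[C@@]21CC[C@@H]2C[C@H]1C2(C)C)(C(C)C)C(C)C
F15 | step 17 | gem-dimethyl diketone: carbonyl at C-e and C-c, gem-dimethyl at C-d, methyl enol ether at C-a | COC1=C(C)C(=O)C(C)(C)C(=O)[C@@]12[C@@H](C(C)C)CC[C@@]21CC[C@@H]2C[C@H]1C2(C)C
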